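**Plan**
- Retrosynthesis: the benzyl ether on O7 and a triflate on O5 are the last masks. Beneath them ring C is cut at three bonds at once (O1–C8a, C4a–C4, O1–C2), giving an arylpropiolic acid (ring B, C2, C3, C4, O1, O4) and a ring A aryne across C4a–C8a.
- Enabling feature: O1 and C4 stand on the adjacent ring A carbons C8a and C4a. With triflates on C5 and C8a around a silyl group on C4a, ring A is mirror-symmetric through C4a and C7, so either triflate may leave and the one left on C5 polarises the aryne.
- Forward: ring A is bought as syringol and decorated (benzylation, dibromination, C–Br to C–OH, bromination between the hydroxyls, retro-Brook silyl shift, bis-triflation). Ring B is bought as the aryl alkyne and carboxylated.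
- Ring C is the only ring made, in the aryne step; triflate hydrolysis and hydrogenolysis then free the 5- and 7-hydroxyls.
- Stereochemistry: the target is achiral; no stereocenter is made or carried.

Key step: step 8

Assumption: in the aryne the triflyloxy group on C5 is taken to out-direct the methoxy group on C8, so the carboxylate adds to C8a; the three starting materials are taken as purchased.

Step 1
Reactants: 1 2,6-dimethoxyphenol (syringol); 2 benzyl bromide
Product: 3 2-(benzyloxy)-1,3-dimethoxybenzene
Conditions: K2CO3, DMF, 60 °C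
Reagents that add atoms: none
Why: Williamson ether synthesis on the acidic, hindered phenoxide marks the future O7 with a group that later leaves by hydrogenolysis while the methyl ethers stay.

Step 2
Reactants: 3 2-(benzyloxy)-1,3-dimethoxybenzene
Product: 4 3-(benzyloxy)-1,5-dibromo-2,4-dimethoxybenzene
Conditions: NBS (2.2 equiv), MeCN, dark, rt to 50 °C
Reagents that add atoms: N-bromosuccinimide, O=C1CCC(=O)N1Br
Why: Electrophilic aromatic bromination places each bromine ortho to one methoxy group and para to the other, while the carbon para to the doubly flanked, twisted benzyloxy group stays free, as in the dibromination of 1,2,3-trimethoxybenzene.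

Step 3
Reactants: 4 3-(benzyloxy)-1,5-dibromo-2,4-dimethoxybenzene
Product: 6 5-(benzyloxy)-4,6-dimethoxybenzene-1,3-diol, via aryl bis(pinacolboronate) 5 (not isolated)
Conditions: B2pin2 (2.6 equiv), Pd(dppf)Cl2 (5 mol %), KOAc, 1,4-dioxane, 90 °C; filter, then 30% H2O2, aq NaOH, THF, 0 °C; Na2S2O3 quench
Reagents that add atoms: hydrogen peroxide, OO (both hydroxyl oxygens); bis(pinacolato)diboron, CC1(C)OB(OC1(C)C)B1OC(C)(C)C(C)(C)O1 (boron of 5 only)
Why: Miyaura borylation of both C–Br bonds followed by peroxide oxidation of the C–B bonds (aryl shift from boron to oxygen) replaces each bromine by hydroxyl at the same carbon and leaves the benzyl and methyl ethers untouched.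

Step 4
Reactants: 6 5-(benzyloxy)-4,6-dimethoxybenzene-1,3-diol
Product: 7 5-(benzyloxy)-2-bromo-4,6-dimethoxybenzene-1,3-diol
Conditions: NBS (1.0 equiv), CH2Cl2, −78 to 0 °C
Reagents that add atoms: N-bromosuccinimide, O=C1CCC(=O)N1Br
Why: Electrophilic bromination of a phenol can only go to C2, the one unsubstituted carbon of this ring, which is activated by both flanking hydroxyls.

Step 5
Reactants: 7 5-(benzyloxy)-2-bromo-4,6-dimethoxybenzene-1,3-diol
Product: 10 5-(benzyloxy)-4,6-dimethoxy-2-(trimethylsilyl)benzene-1,3-diol, via bis(trimethylsilyl) ether 8 (not isolated), via C-silyl lithium phenolate 9 (not isolated)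
Conditions: HMDS, THF, 70 °C, evaporate; n-BuLi (1.1 equiv), THF, −78 °C to rt; sat. aq NH4Cl, 0 °C to rt
Reagents that add atoms: hexamethyldisilazane, C[Si](C)(C)N[Si](C)(C)C (the trimethylsilyl group on C2); n-butyllithium, [Li]CCCC (lithium of 9 only)
Why: After O-silylation, bromine–lithium exchange at −78 °C (faster than benzylic deprotonation) triggers a 1,3 O-to-C silyl shift (retro-Brook rearrangement) driven by phenolate formation, and the remaining labile aryl O–Si bond is hydrolysed on mild aqueous work-up.

Step 6
Reactants: 10 5-(benzyloxy)-4,6-dimethoxy-2-(trimethylsilyl)benzene-1,3-diol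
Product: 11 5-(benzyloxy)-4,6-dimethoxy-2-(trimethylsilyl)-1,3-phenylene bis(trifluoromethanesulfonate)
Conditions: Tf2O (2.5 equiv), pyridine, CH2Cl2, −40 to 0 °C
Reagents that add atoms: trifluoromethanesulfonic anhydride, O=S(=O)(OS(=O)(=O)C(F)(F)F)C(F)(F)F
Why: O-sulfonylation of both phenols with triflic anhydride and pyridine is the standard final step towards 2-silylaryl triflates and keeps the mirror plane through C2 and C5 of the benzene ring.

Step 7
Reactants: 12 5-ethynyl-1,2,3-trimethoxybenzene
Product: 14 3-(3,4,5-trimethoxyphenyl)prop-2-ynoic acid, via lithium acetylide 13 (not isolated)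
Conditions: n-BuLi, THF, −78 °C; CO2 (g), −78 °C to rt; 1 M HCl
Reagents that add atoms: carbon dioxide, O=C=O; n-butyllithium, [Li]CCCC (lithium of 13 only)
Why: Deprotonation of the terminal alkyne and carboxylation of the lithium acetylide with CO2 is the standard preparation of arylpropiolic acids.

Step 8
Reactants: 11 5-(benzyloxy)-4,6-dimethoxy-2-(trimethylsilyl)-1,3-phenylene bis(trifluoromethanesulfonate); 14 3-(3,4,5-trimethoxyphenyl)prop-2-ynoic acid
Product: 17 7-(benzyloxy)-6,8-dimethoxy-4-oxo-2-(3,4,5-trimethoxyphenyl)-4H-chromen-5-yl trifluoromethanesulfonate, via 3-triflyloxyaryne 15 (not isolated), via 2-hydroxyaryl ynone 16 (not isolated)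
Conditions: CsF (5 equiv), 14 (1.5 equiv), THF, 125 °C, sealed tube
Reagents that add atoms: none
Why: Fluoride removes the silyl group of 11 and either of its two equivalent triflates leaves, so the single aryne 15 forms with the second triflate still on C5; the cesium carboxylate of 14 adds through oxygen to C8a (O1–C8a), the resulting C4a aryl anion attacks its own ester carbonyl through a four-membered ring (C4a–C4) that opens to the phenoxide of ynone 16, and this phenoxide adds to the alkyne (O1–C2). The closest known reaction type is the insertion of arynes into the C–O bond of carboxylic acids, which turns arylpropiolic acids into flavones, run here on a 3-triflyloxyaryne, a class known to take up sigma bonds (for example N–Si) with the triflate left in place. Ring C, the only ring formed, closes by 6-endo-dig oxa-Michael addition of the phenoxide to the ynone, and the four-membered ring is transient. No stereocenter is created. The step needs the carboxylate at C8a and not at C4a: the triflyloxy group on C5 is a stronger inductive acceptor and bulkier than the methoxy group on C8, so attack beside the methoxy group, which puts the developing negative charge on C4a next to the triflate, should be preferred, and the mirror symmetry of 11 makes the choice of leaving triflate irrelevant. Acyl transfer must also outrun loss of the C5 triflate from the aryl anion and its protonation, which the ortho-held conjugated ynoate carbonyl, the excess CsF (acid present only as carboxylate) and dry conditions favour.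

Step 9
Reactants: 17 7-(benzyloxy)-6,8-dimethoxy-4-oxo-2-(3,4,5-trimethoxyphenyl)-4H-chromen-5-yl trifluoromethanesulfonate
Product: 18 7-(benzyloxy)-5-hydroxy-6,8-dimethoxy-2-(3,4,5-trimethoxyphenyl)-4H-chromen-4-one
Conditions: Et4NOH (aq, 2.5 equiv), 1,4-dioxane, rt; 1 M HCl work-up
Reagents that add atoms: none
Why: Hydroxide attacks sulfur of the aryl triflate (S–O cleavage, a known mild triflate deprotection) and releases the C5 phenoxide, stabilised by the peri carbonyl, while the ethers and the pyranone are stable at room temperature.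

Step 10
Reactants: 18 7-(benzyloxy)-5-hydroxy-6,8-dimethoxy-2-(3,4,5-trimethoxyphenyl)-4H-chromen-4-one
Product: 19 5,7-dihydroxy-6,8-dimethoxy-2-(3,4,5-trimethoxyphenyl)-4H-chromen-4-one (5,7-dihydroxy-6,8,3',4',5'-pentamethoxyflavone)
Conditions: H2 (1 atm), 10% Pd/C, EtOAc–MeOH, rt
Reagents that add atoms: none
Why: Hydrogenolysis of the benzyl ether frees the C7 hydroxyl; the methyl ethers are inert and the C2–C3 double bond of the pyranone should survive if the reaction is stopped after one equivalent of hydrogen.

**Compound list**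
1 | 2,6-dimethoxyphenol (syringol) | COc1cccc(OC)c1O | starting material
2 | benzyl bromide | BrCc1ccccc1 | starting material
3 | 2-(benzyloxy)-1,3-dimethoxybenzene | COc1cccc(OC)c1OCc1ccccc1 | intermediate
4 | 3-(benzyloxy)-1,5-dibromo-2,4-dimethoxybenzene | COc1c(Br)cc(Br)c(OC)c1OCc1ccccc1 | intermediate
5 | 2,2'-[5-(benzyloxy)-4,6-dimethoxy-1,3-phenylene]bis(4,4,5,5-tetramethyl-1,3,2-dioxaborolane) | COc1c(B2OC(C)(C)C(C)(C)O2)cc(B2OC(C)(C)C(C)(C)O2)c(OC)c1OCc1ccccc1 | intermediate
6 | 5-(benzyloxy)-4,6-dimethoxybenzene-1,3-diol | COc1c(O)cc(O)c(OC)c1OCc1ccccc1 | intermediate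
7 | 5-(benzyloxy)-2-bromo-4,6-dimethoxybenzene-1,3-diol | COc1c(O)c(Br)c(O)c(OC)c1OCc1ccccc1 | intermediate
8 | [5-(benzyloxy)-2-bromo-4,6-dimethoxy-1,3-phenylene]bis(oxy)bis(trimethylsilane) | COc1c(O[Si](C)(C)C)c(Br)c(O[Si](C)(C)C)c(OC)c1OCc1ccccc1 | intermediate
9 | lithium 3-(benzyloxy)-2,4-dimethoxy-6-(trimethylsilyl)-5-[(trimethylsilyl)oxy]phenolate | [Li+].COc1c([O-])c([Si](C)(C)C)c(O[Si](C)(C)C)c(OC)c1OCc1ccccc1 | intermediate
10 | 5-(benzyloxy)-4,6-dimethoxy-2-(trimethylsilyl)benzene-1,3-diol | COc1c(O)c([Si](C)(C)C)c(O)c(OC)c1OCc1ccccc1 | intermediate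
11 | 5-(benzyloxy)-4,6-dimethoxy-2-(trimethylsilyl)-1,3-phenylene bis(trifluoromethanesulfonate) | COc1c(OCc2ccccc2)c(OC)c(OS(=O)(=O)C(F)(F)F)c([Si](C)(C)C)c1OS(=O)(=O)C(F)(F)F | intermediate
12 | 5-ethynyl-1,2,3-trimethoxybenzene | C#Cc1cc(OC)c(OC)c(OC)c1 | starting material
13 | lithium (3,4,5-trimethoxyphenyl)acetylide | [Li]C#Cc1cc(OC)c(OC)c(OC)c1 | intermediate
14 | 3-(3,4,5-trimethoxyphenyl)prop-2-ynoic acid | OC(=O)C#Cc1cc(OC)c(OC)c(OC)c1 | intermediate
15 | 3-(benzyloxy)-2,4-dimethoxy-5,6-didehydrophenyl trifluoromethanesulfonate (aryne) | COC1=C(OCc2ccccc2)C(OC)=C(OS(=O)(=O)C(F)(F)F)C#C1 | intermediate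
16 | 3-(benzyloxy)-5-hydroxy-2,4-dimethoxy-6-[3-(3,4,5-trimethoxyphenyl)prop-2-ynoyl]phenyl trifluoromethanesulfonate (present as its cesium phenoxide) | COc1cc(C#CC(=O)c2c(O)c(OC)c(OCc3ccccc3)c(OC)c2OS(=O)(=O)C(F)(F)F)cc(OC)c1OC | intermediate
17 | 7-(benzyloxy)-6,8-dimethoxy-4-oxo-2-(3,4,5-trimethoxyphenyl)-4H-chromen-5-yl trifluoromethanesulfonate | O=c1cc(-c2cc(OC)c(OC)c(OC)c2)oc2c(OC)c(OCc3ccccc3)c(OC)c(OS(=O)(=O)C(F)(F)F)c12 | intermediate
18 | 7-(benzyloxy)-5-hydroxy-6,8-dimethoxy-2-(3,4,5-trimethoxyphenyl)-4H-chromen-4-one | O=c1cc(-c2cc(OC)c(OC)c(OC)c2)oc2c(OC)c(OCc3ccccc3)c(OC)c(O)c12 | intermediate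
19 | 5,7-dihydroxy-6,8-dimethoxy-2-(3,4,5-trimethoxyphenyl)-4H-chromen-4-one | COc1cc(-c2cc(=O)c3c(O)c(OC)c(O)c(OC)c3o2)cc(OC)c1OC | target

Total steps: 10. Longest linear sequence: 9 (steps 1–6, 8, 9, 10); step 7 is the one-step side branch.

**Steps most likely to fail**

Step 8. Three processes may divert it:
- the carboxylate may add to C4a if the methoxy group on C8 competes well with the triflyloxy group, which carries the acyl group to the wrong ring carbon;
- the C4a aryl anion may expel the C5 triflate (a second aryne) before the acyl shift;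
- the anion may be protonated, stopping at the aryl ester.

Partial loss of the C5 triflate from 17 under fluoride would be harmless, since step 9 removes it anyway. The fallback uses no aryne and sets out from 6:
- C-acetylation at the only free ring carbon (Ac2O, BF3·OEt2, Friedel–Crafts/Fries type) should give 1-[4-(benzyloxy)-2,6-dihydroxy-3,5-dimethoxyphenyl]ethan-1-one F1.
- Its polyanion (LiN(SiMe3)2, 4 equiv, THF, −78 °C) is C-aroylated with 3,4,5-trimethoxybenzoyl chloride (Claisen-type, the one-pot form of the Baker–Venkataraman sequence) to give 1-[4-(benzyloxy)-2,6-dihydroxy-3,5-dimethoxyphenyl]-3-(3,4,5-trimethoxyphenyl)propane-1,3-dione F2.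
- Cyclodehydration (cat. H2SO4, AcOH, 95 °C) closes ring C.

Because the two ortho hydroxyls of F2 are equivalent, only one flavone can form. It is 18, where the route is rejoined before step 10.

Step 5. The electron-rich aryl–silicon bond of 10, ortho to two hydroxyls, may be lost by ipso protonation while the second hydroxyl is unmasked, or the silyl shift may stall on the crowded ring. The fallback sets out from 7 and runs through 8 and 9 as before, but 9 is trapped with Tf2O at −78 °C instead of water. This gives 3-(benzyloxy)-2,4-dimethoxy-6-(trimethylsilyl)-5-[(trimethylsilyl)oxy]phenyl trifluoromethanesulfonate F3. Brief dilute aqueous acid then cleaves only the O–Si bond to 3-(benzyloxy)-5-hydroxy-2,4-dimethoxy-6-(trimethylsilyl)phenyl trifluoromethanesulfonate F4, whose ring is deactivated towards protonation by the triflate. Tf2O and pyridine convert F4 into 11, where the route is rejoined; the free silyl diol 10 is never formed.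

Step 4. The brominating agent may oxidise the pentaoxygenated resorcinol to a quinone instead of substituting it. The fallback sets out from 6 and introduces silicon by C–H lithiation:
- Et2NCOCl and K2CO3 in MeCN give 5-(benzyloxy)-4,6-dimethoxy-1,3-phenylene bis(diethylcarbamate) F5.
- Directed ortho-metalation at the one ring C–H between the two carbamates with in situ quench (lithium 2,2,6,6-tetramethylpiperidide, Me3SiCl, THF, −78 °C) gives 5-(benzyloxy)-4,6-dimethoxy-2-(trimethylsilyl)-1,3-phenylene bis(diethylcarbamate) F6.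
- LiAlH4 in THF removes both carbamates under non-protic conditions and returns the route at 10.

**Further compounds**
F1 | step 8 | 1-[4-(benzyloxy)-2,6-dihydroxy-3,5-dimethoxyphenyl]ethan-1-one | CC(=O)c1c(O)c(OC)c(OCc2ccccc2)c(OC)c1O
F2 | step 8 | 1-[4-(benzyloxy)-2,6-dihydroxy-3,5-dimethoxyphenyl]-3-(3,4,5-trimethoxyphenyl)propane-1,3-dione | COc1cc(C(=O)CC(=O)c2c(O)c(OC)c(OCc3ccccc3)c(OC)c2O)cc(OC)c1OC
F3 | step 5 | 3-(benzyloxy)-2,4-dimethoxy-6-(trimethylsilyl)-5-[(trimethylsilyl)oxy]phenyl trifluoromethanesulfonate | COc1c(OS(=O)(=O)C(F)(F)F)c([Si](C)(C)C)c(O[Si](C)(C)C)c(OC)c1OCc1ccccc1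
F4 | step 5 | 3-(benzyloxy)-5-hydroxy-2,4-dimethoxy-6-(trimethylsilyl)phenyl trifluoromethanesulfonate | COc1c(OS(=O)(=O)C(F)(F)F)c([Si](C)(C)C)c(O)c(OC)c1OCc1ccccc1
F5 | step 4 | 5-(benzyloxy)-4,6-dimethoxy-1,3-phenylene bis(diethylcarbamate) | CCN(CC)C(=O)Oc1cc(OC(=O)N(CC)CC)c(OC)c(OCc2ccccc2)c1OC
F6 | step 4 | 5-(benzyloxy)-4,6-dimethoxy-2-(trimethylsilyl)-1,3-phenylene bis(diethylcarbamate) | CCN(CC)C(=O)Oc1c([Si](C)(C)C)c(OC(=O)N(CC)CC)c(OC)c(OCc2ccccc2)c1OC
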